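**Retrosynthetic overview**
1. Target 22 ⇐ bis-pivalate 21 (free the two guaiacyl phenols) ⇐ alcohol 18 + p-coumaric acid 20 (Mitsunobu ester bond).
2. 18 ⇐ (R)-2-aryl-2H-chromene 15 by oxidative ring contraction: the ring A carbon C4a shifts from C4 to C3, old C4 becomes the CH2OH carbon, and C3 is set trans to C2.
3. 15 ⇐ 3-formylchromene 14 (decarbonylation) ⇐ salicylaldehyde 11 + enal 13 (organocatalytic oxa-Michael/aldol, sets C2).
4. 11 ⇐ ortho-formylation of phenol ester 10 ⇐ dihydroconiferyl alcohol 9 + O-pivaloylferulic acid 6; 6, 9 and 13 all come from 4-iodoguaiacol 3 ⇐ catechol 1 by Heck reactions with acrylic acid, allyl alcohol and acrolein; 20 ⇐ 4-iodophenol.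
5. Ring order: the pyran ring is built first (step 9), then contracted to the dihydrofuran ring (step 11); the benzene rings are bought.

Assumption: the target is the (2R,3S)-trans isomer encoded by the SMILES, and the facial sense of the prolinol silyl ether catalyst in step 9 follows the usual model (attack anti to the CPh2OSiMe3 group); the antipodal catalyst would be used if the sense proved opposite.

**Step 1**
Reactants: 1 catechol
Product: 2 2-methoxyphenol (guaiacol)
Conditions: MeI (1.0 equiv), K2CO3 (1.0 equiv), acetone, 56 °C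
Reagents that add atoms: iodomethane, CI
Why: Williamson mono-O-methylation of the catechol monoanion; guaiacol is separated from veratrole and catechol by base extraction and distillation.

**Step 2**
Reactants: 2 2-methoxyphenol
Product: 3 4-iodo-2-methoxyphenol
Conditions: NaI (1.0 equiv), NaOH (1.0 equiv), aq. NaOCl (1.0 equiv), MeOH, 0 °C
Reagents that add atoms: sodium iodide, [Na+].[I-]
Why: Electrophilic aromatic iodination of the phenoxide by hypoiodite formed in the flask, directed para to the phenoxide oxygen.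

**Step 3**
Reactants: 3 4-iodo-2-methoxyphenol
Product: 4 4-iodo-2-methoxyphenyl pivalate
Conditions: PivCl (1.1 equiv), Et3N, DMAP (5 mol%), CH2Cl2, 0 °C to rt
Reagents that add atoms: pivaloyl chloride, CC(C)(C)C(Cl)=O
Why: O-acylation; the pivalate is a robust, electron-withdrawing phenol protecting group that keeps the guaiacyl rings inert to the oxidant and poor at migrating in step 11.

**Step 4**
Reactants: 4 4-iodo-2-methoxyphenyl pivalate; 5 acrylic acid
Product: 6 (E)-3-[3-methoxy-4-(pivaloyloxy)phenyl]prop-2-enoic acid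
Conditions: Pd(OAc)2 (2 mol%), P(o-tol)3 (4 mol%), Et3N (3 equiv), MeCN, 80 °C; then aq. HCl
Reagents that add atoms: none
Why: Mizoroki–Heck reaction of the aryl iodide with acrylic acid; syn insertion and syn β-hydride elimination give the E acid.

**Step 5**
Reactants: 3 4-iodo-2-methoxyphenol; 7 allyl alcohol
Product: 9 4-(3-hydroxypropyl)-2-methoxyphenol, via 3-(4-hydroxy-3-methoxyphenyl)propanal 8 (not isolated)
Conditions: Pd(OAc)2 (2 mol%), nBu4NCl (1 equiv), NaHCO3 (2.5 equiv), DMF, 50 °C; then MeOH, NaBH4, 0 °C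
Reagents that add atoms: none
Why: Jeffery-type Heck reaction with allyl alcohol, in which β-hydride elimination toward the carbinol gives the enol and hence the 3-arylpropanal, reduced in the same pot by borohydride.

**Step 6**
Reactants: 9 4-(3-hydroxypropyl)-2-methoxyphenol; 6 (E)-3-[3-methoxy-4-(pivaloyloxy)phenyl]prop-2-enoic acid
Product: 10 3-(4-hydroxy-3-methoxyphenyl)propyl (E)-3-[3-methoxy-4-(pivaloyloxy)phenyl]prop-2-enoate
Conditions: PPh3 (1.3 equiv), DIAD (1.3 equiv), THF, 0 °C to rt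
Reagents that add atoms: none
Why: Mitsunobu esterification; only the primary alcohol is activated, and the carboxylic acid (pKa about 4.5) outcompetes the phenol (pKa about 10) as the nucleophile.

**Step 7**
Reactants: 10 3-(4-hydroxy-3-methoxyphenyl)propyl (E)-3-[3-methoxy-4-(pivaloyloxy)phenyl]prop-2-enoate
Product: 11 3-(3-formyl-4-hydroxy-5-methoxyphenyl)propyl (E)-3-[3-methoxy-4-(pivaloyloxy)phenyl]prop-2-enoate
Conditions: MgCl2 (2 equiv), Et3N (4 equiv), (CH2O)n (6 equiv), MeCN, 80 °C
Reagents that add atoms: paraformaldehyde (formaldehyde), C=O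
Why: Casnati–Skattebøl ortho-formylation through the magnesium phenoxide; the only free ortho position is attacked, and the hindered pivalate and the cinnamate ester are not touched.

**Step 8**
Reactants: 4 4-iodo-2-methoxyphenyl pivalate; 12 acrolein
Product: 13 (E)-3-[3-methoxy-4-(pivaloyloxy)phenyl]prop-2-enal
Conditions: Pd(OAc)2 (3 mol%), nBu4NCl (1 equiv), NaHCO3 (2.5 equiv), DMF, 40 °C
Reagents that add atoms: none
Why: Jeffery-type (phase-transfer) Heck reaction; the mild bicarbonate conditions tolerate acrolein and the aryl ester and give the E enal.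

**Step 9**
Reactants: 11 3-(3-formyl-4-hydroxy-5-methoxyphenyl)propyl (E)-3-[3-methoxy-4-(pivaloyloxy)phenyl]prop-2-enoate; 13 (E)-3-[3-methoxy-4-(pivaloyloxy)phenyl]prop-2-enal
Product: 14 3-[(2S)-3-formyl-8-methoxy-2-[3-methoxy-4-(pivaloyloxy)phenyl]-2H-chromen-6-yl]propyl (E)-3-[3-methoxy-4-(pivaloyloxy)phenyl]prop-2-enoate
Conditions: (R)-α,α-diphenylprolinol trimethylsilyl ether (20 mol%), 2-nitrobenzoic acid (20 mol%), 4 Å MS, toluene, rt
Reagents that add atoms: none
Why: Organocatalytic domino oxa-Michael/aldol condensation (iminium, then enamine activation): the phenol adds to the β-carbon of the iminium ion on the face away from the CPh2OSiMe3 group, which sets C2 as S, and intramolecular aldol condensation closes the pyran ring.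

**Step 10**
Reactants: 14 3-[(2S)-3-formyl-8-methoxy-2-[3-methoxy-4-(pivaloyloxy)phenyl]-2H-chromen-6-yl]propyl (E)-3-[3-methoxy-4-(pivaloyloxy)phenyl]prop-2-enoate
Product: 15 3-[(2R)-8-methoxy-2-[3-methoxy-4-(pivaloyloxy)phenyl]-2H-chromen-6-yl]propyl (E)-3-[3-methoxy-4-(pivaloyloxy)phenyl]prop-2-enoate
Conditions: RhCl(PPh3)3 (1.1 equiv), toluene, 85 °C
Reagents that add atoms: none
Why: Tsuji–Wilkinson decarbonylation of the enal (C–H oxidative addition, CO extrusion, reductive elimination); C2 is untouched and its descriptor changes from S to R only because C3 loses CIP priority.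

**Step 11**
Reactants: 15 3-[(2R)-8-methoxy-2-[3-methoxy-4-(pivaloyloxy)phenyl]-2H-chromen-6-yl]propyl (E)-3-[3-methoxy-4-(pivaloyloxy)phenyl]prop-2-enoate
Product: 18 3-[(2R,3S)-3-(hydroxymethyl)-7-methoxy-2-[3-methoxy-4-(pivaloyloxy)phenyl]-2,3-dihydro-1-benzofuran-5-yl]propyl (E)-3-[3-methoxy-4-(pivaloyloxy)phenyl]prop-2-enoate, via dimethyl acetal 16 (not isolated), via aldehyde 17 (not isolated)
Conditions: PhI(OH)OTs (1.2 equiv), MeOH, −20 to 0 °C; then 1 M aq. HCl, THF, rt; then NaBH4, MeOH, 0 °C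
Reagents that add atoms: water, O (methanol, CO, leaves its methoxy groups only in the non-isolated acetal 16)
Why: Proposed new method: trivalent-iodine ring contraction of an enantioenriched 2-aryl-2H-chromene with transfer of the C2 configuration; the iodane adds to C3 of the styrene-type C3=C4 bond anti to the C2 aryl group, methanol traps the C4 cation (stabilised by ring A and its ortho oxygen) trans to iodine, and the ring A carbon C4a, antiperiplanar to the equatorial C3–I bond, shifts from C4 to C3 with loss of PhI and inversion at C3, giving a methoxy-oxocarbenium ion (then acetal 16) with C3 trans to C2, while the pivalate makes ring B a poor migrating group so the competing C2-to-C3 aryl shift is suppressed; hydrolysis and borohydride reduction then give 18; closest known reaction type: the PhI(OH)OTs- or trivalent-thallium-mediated ring contraction of 1,2-dihydronaphthalenes to indanes and of flavanones to 2-aryl-2,3-dihydrobenzofuran-3-carboxylates.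

**Step 12**
Reactants: 19 4-iodophenol; 5 acrylic acid
Product: 20 (E)-3-(4-hydroxyphenyl)prop-2-enoic acid (p-coumaric acid)
Conditions: Pd(OAc)2 (1 mol%), Et3N (3 equiv), MeCN/H2O, 85 °C; then aq. HCl
Reagents that add atoms: none
Why: Mizoroki–Heck reaction, which tolerates the free phenol and gives the E acid.

**Step 13**
Reactants: 18 3-[(2R,3S)-3-(hydroxymethyl)-7-methoxy-2-[3-methoxy-4-(pivaloyloxy)phenyl]-2,3-dihydro-1-benzofuran-5-yl]propyl (E)-3-[3-methoxy-4-(pivaloyloxy)phenyl]prop-2-enoate; 20 p-coumaric acid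
Product: 21 3-[(2R,3S)-3-{[(E)-3-(4-hydroxyphenyl)prop-2-enoyl]oxymethyl}-7-methoxy-2-[3-methoxy-4-(pivaloyloxy)phenyl]-2,3-dihydro-1-benzofuran-5-yl]propyl (E)-3-[3-methoxy-4-(pivaloyloxy)phenyl]prop-2-enoate
Conditions: PPh3 (1.5 equiv), DIAD (1.5 equiv), THF, 0 °C to rt
Reagents that add atoms: none
Why: Mitsunobu esterification of the only free hydroxyl of 18; the carboxylic acid, not the phenol of 20, is the nucleophile, and no stereocentre is involved because the reacting carbon is CH2.

**Step 14**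
Reactants: 21 bis-pivalate of the target
Product: 22 (+)-Boehmenan X
Conditions: N2H4·H2O (6 equiv), THF/MeOH, 0 °C to rt
Reagents that add atoms: none
Why: Chemoselective hydrazinolysis; aryl esters are far better acyl donors toward amine nucleophiles than alkyl cinnamates, so both pivalates are removed while the two cinnamate esters and the stereocentres stay.

**Compound list**
1 | catechol (benzene-1,2-diol) | Oc1ccccc1O | starting material
2 | 2-methoxyphenol (guaiacol) | COc1ccccc1O | intermediate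
3 | 4-iodo-2-methoxyphenol | COc1cc(I)ccc1O | intermediate
4 | 4-iodo-2-methoxyphenyl pivalate | COc1cc(I)ccc1OC(=O)C(C)(C)C | intermediate
5 | acrylic acid | C=CC(=O)O | starting material
6 | (E)-3-[3-methoxy-4-(pivaloyloxy)phenyl]prop-2-enoic acid | COc1cc(/C=C/C(=O)O)ccc1OC(=O)C(C)(C)C | intermediate
7 | allyl alcohol (prop-2-en-1-ol) | C=CCO | starting material
8 | 3-(4-hydroxy-3-methoxyphenyl)propanal | COc1cc(CCC=O)ccc1O | intermediate
9 | 4-(3-hydroxypropyl)-2-methoxyphenol (dihydroconiferyl alcohol) | COc1cc(CCCO)ccc1O | intermediate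
10 | 3-(4-hydroxy-3-methoxyphenyl)propyl (E)-3-[3-methoxy-4-(pivaloyloxy)phenyl]prop-2-enoate | COc1cc(CCCOC(=O)/C=C/c2ccc(OC(=O)C(C)(C)C)c(OC)c2)ccc1O | intermediate
11 | 3-(3-formyl-4-hydroxy-5-methoxyphenyl)propyl (E)-3-[3-methoxy-4-(pivaloyloxy)phenyl]prop-2-enoate | COc1cc(CCCOC(=O)/C=C/c2ccc(OC(=O)C(C)(C)C)c(OC)c2)cc(C=O)c1O | intermediate
12 | acrolein (prop-2-enal) | C=CC=O | starting material
13 | (E)-3-[3-methoxy-4-(pivaloyloxy)phenyl]prop-2-enal | COc1cc(/C=C/C=O)ccc1OC(=O)C(C)(C)C | intermediate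
14 | 3-[(2S)-3-formyl-8-methoxy-2-[3-methoxy-4-(pivaloyloxy)phenyl]-2H-chromen-6-yl]propyl (E)-3-[3-methoxy-4-(pivaloyloxy)phenyl]prop-2-enoate | COc1cc(/C=C/C(=O)OCCCc2cc(OC)c3c(c2)C=C(C=O)[C@H](c2ccc(OC(=O)C(C)(C)C)c(OC)c2)O3)ccc1OC(=O)C(C)(C)C | intermediate
15 | 3-[(2R)-8-methoxy-2-[3-methoxy-4-(pivaloyloxy)phenyl]-2H-chromen-6-yl]propyl (E)-3-[3-methoxy-4-(pivaloyloxy)phenyl]prop-2-enoate | COc1cc(/C=C/C(=O)OCCCc2cc(OC)c3c(c2)C=C[C@H](c2ccc(OC(=O)C(C)(C)C)c(OC)c2)O3)ccc1OC(=O)C(C)(C)C | intermediate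
16 | 3-[(2R,3R)-3-(dimethoxymethyl)-7-methoxy-2-[3-methoxy-4-(pivaloyloxy)phenyl]-2,3-dihydro-1-benzofuran-5-yl]propyl (E)-3-[3-methoxy-4-(pivaloyloxy)phenyl]prop-2-enoate | COc1cc(/C=C/C(=O)OCCCc2cc(OC)c3c(c2)[C@@H](C(OC)OC)[C@H](c2ccc(OC(=O)C(C)(C)C)c(OC)c2)O3)ccc1OC(=O)C(C)(C)C | intermediate
17 | 3-[(2R,3R)-3-formyl-7-methoxy-2-[3-methoxy-4-(pivaloyloxy)phenyl]-2,3-dihydro-1-benzofuran-5-yl]propyl (E)-3-[3-methoxy-4-(pivaloyloxy)phenyl]prop-2-enoate | COc1cc(/C=C/C(=O)OCCCc2cc(OC)c3c(c2)[C@@H](C=O)[C@H](c2ccc(OC(=O)C(C)(C)C)c(OC)c2)O3)ccc1OC(=O)C(C)(C)C | intermediate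
18 | 3-[(2R,3S)-3-(hydroxymethyl)-7-methoxy-2-[3-methoxy-4-(pivaloyloxy)phenyl]-2,3-dihydro-1-benzofuran-5-yl]propyl (E)-3-[3-methoxy-4-(pivaloyloxy)phenyl]prop-2-enoate | COc1cc(/C=C/C(=O)OCCCc2cc(OC)c3c(c2)[C@@H](CO)[C@H](c2ccc(OC(=O)C(C)(C)C)c(OC)c2)O3)ccc1OC(=O)C(C)(C)C | intermediate
19 | 4-iodophenol | Oc1ccc(I)cc1 | starting material
20 | (E)-3-(4-hydroxyphenyl)prop-2-enoic acid (p-coumaric acid) | OC(=O)/C=C/c1ccc(O)cc1 | intermediate
21 | 3-[(2R,3S)-3-{[(E)-3-(4-hydroxyphenyl)prop-2-enoyl]oxymethyl}-7-methoxy-2-[3-methoxy-4-(pivaloyloxy)phenyl]-2,3-dihydro-1-benzofuran-5-yl]propyl (E)-3-[3-methoxy-4-(pivaloyloxy)phenyl]prop-2-enoate | COc1cc(/C=C/C(=O)OCCCc2cc(OC)c3c(c2)[C@@H](COC(=O)/C=C/c2ccc(O)cc2)[C@H](c2ccc(OC(=O)C(C)(C)C)c(OC)c2)O3)ccc1OC(=O)C(C)(C)C | intermediate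
22 | (+)-Boehmenan X, 3-[(2R,3S)-2-(4-hydroxy-3-methoxyphenyl)-3-{[(E)-3-(4-hydroxyphenyl)prop-2-enoyl]oxymethyl}-7-methoxy-2,3-dihydro-1-benzofuran-5-yl]propyl (E)-3-(4-hydroxy-3-methoxyphenyl)prop-2-enoate | COc1cc(/C=C/C(=O)OCCCc2cc(OC)c3c(c2)[C@@H](COC(=O)/C=C/c2ccc(O)cc2)[C@H](c2ccc(O)c(OC)c2)O3)ccc1O | target

**Step count and risks**
Total steps: 14. Longest linear sequence: 11 steps (1 → 2 → 3 → 4 → 6 → 10 → 11 → 14 → 15 → 18 → 21 → 22).

Steps most likely to fail:

Step 11 (the proposed new ring contraction). It could give the trans-3,4-dimethoxy addition product instead of the shift, a competing shift of ring B, or over-oxidation. The fallback uses known stepwise halonium chemistry, sets out from chromene 15 and comes back at acetal 16. NBS in MeOH at 0 °C adds anti across C3=C4 (standard methoxybromination of 2H-chromenes, bromine anti to the C2 aryl group) to give 3-[(2S,3R,4S)-3-bromo-4,8-dimethoxy-2-[3-methoxy-4-(pivaloyloxy)phenyl]chroman-6-yl]propyl (E)-3-[3-methoxy-4-(pivaloyloxy)phenyl]prop-2-enoate F1. AgBF4 in MeOH/CH2Cl2 at 0 °C then pulls off bromide with the same anti shift of the ring A carbon (silver-assisted ring contraction of a halohydrin ether), giving 16, which is hydrolysed and reduced to 18 as in step 11.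

Step 10 (decarbonylation). The hindered trisubstituted enal may react sluggishly, and prolonged heating could erode the C2 configuration. The fallback sets out from phenol 10 and enal 13 and comes back at 15, bypassing steps 7, 9 and 10. PhB(OH)2 (1.2 equiv) and catalytic propionic acid in refluxing toluene (Dean–Stark) condense the two partners directly, by ortho-hydroxyalkylation and ring closure of the ortho-quinone methide, to the racemic chromene 3-[8-methoxy-2-[3-methoxy-4-(pivaloyloxy)phenyl]-2H-chromen-6-yl]propyl (E)-3-[3-methoxy-4-(pivaloyloxy)phenyl]prop-2-enoate F2. The enantiomers are separated by preparative HPLC on an amylose tris(3,5-dimethylphenylcarbamate) phase, and the (R)-enantiomer 15 is taken on.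

Step 14 (selective removal of two aryl pivalates beside two cinnamate esters). Hydrazine may also attack a cinnamate, most likely the exposed p-coumarate. The fallback changes the order of the end game, sets out from 18 and comes back at 22. N2H4·H2O in THF/MeOH removes the pivalates while only the feruloyl ester is present, giving 3-[(2R,3S)-2-(4-hydroxy-3-methoxyphenyl)-3-(hydroxymethyl)-7-methoxy-2,3-dihydro-1-benzofuran-5-yl]propyl (E)-3-(4-hydroxy-3-methoxyphenyl)prop-2-enoate F3. A Mitsunobu reaction with 20 (PPh3, DIAD, THF, 0 °C) then esterifies the single aliphatic hydroxyl in the presence of the free phenols, since only the carboxylic acid is acidic enough to act as nucleophile, and gives 22 directly.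

**Further compounds**
F1 | step 11 | 3-[(2S,3R,4S)-3-bromo-4,8-dimethoxy-2-[3-methoxy-4-(pivaloyloxy)phenyl]chroman-6-yl]propyl (E)-3-[3-methoxy-4-(pivaloyloxy)phenyl]prop-2-enoate | COc1cc(/C=C/C(=O)OCCCc2cc(OC)c3c(c2)[C@H](OC)[C@@H](Br)[C@H](c2ccc(OC(=O)C(C)(C)C)c(OC)c2)O3)ccc1OC(=O)C(C)(C)C
F2 | step 10 | racemic 3-[8-methoxy-2-[3-methoxy-4-(pivaloyloxy)phenyl]-2H-chromen-6-yl]propyl (E)-3-[3-methoxy-4-(pivaloyloxy)phenyl]prop-2-enoate | COc1cc(/C=C/C(=O)OCCCc2cc(OC)c3c(c2)C=CC(c2ccc(OC(=O)C(C)(C)C)c(OC)c2)O3)ccc1OC(=O)C(C)(C)C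
F3 | step 14 | 3-[(2R,3S)-2-(4-hydroxy-3-methoxyphenyl)-3-(hydroxymethyl)-7-methoxy-2,3-dihydro-1-benzofuran-5-yl]propyl (E)-3-(4-hydroxy-3-methoxyphenyl)prop-2-enoate | COc1cc(/C=C/C(=O)OCCCc2cc(OC)c3c(c2)[C@@H](CO)[C@H](c2ccc(O)c(OC)c2)O3)ccc1O
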